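1. I had 0.110 M of partner against 0.0200 M of protic impurity and 0.10 M each of left-handed and right-handed substrate, so partner was the limiting reagent.

all flasks: left-handed substrate 0.10 M; right-handed substrate 0.10 M; stray impurity 0.43 mM

| charge | partner | protic impurity | free catalyst | remark |
|---|---|---|---|---|
| ash | 0.15 M | 0.020 M | 1 mM | run made earlier |
| elm | 0.24 M | 0.020 M | 1 mM | run made earlier |
| flask | 0.110 M | 0.0200 M | 1.0 mM |  |

- ash (time / min: left-handed product / %): 0.500: 3.4; 1.50: 7.7; 3.00: 13.0; 4.00: 15.7; 6.00: 19.9; 8.00: 23.7
- elm (time / min: left-handed product / %): 0.500: 4.6; 1.50: 12.2; 3.00: 19.7; 4.00: 23.5; 6.00: 29.0; 8.00: 33.2

(readings scatter by 0.3 percentage points)

* apparent order in partner when 30% of the left-handed substrate and right-handed substrate together are converted (percent change of the rate of making left-handed product for one percent more partner charged)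
* apparent order in free catalyst when 30% of the left-handed substrate and right-handed substrate together are converted (percent change of the rate of making left-handed product for one percent more free catalyst charged)

- free catalyst is single-handed; left-handed substrate and right-handed substrate are mirror images of each other, charged as a racemate, each of them at the stated concentration
- the analysis behind the earlier runs scatters by 0.3 percentage points, standard deviation
- no earlier run changes the charge of free catalyst; that part of a forecast is a guess

2. I turned the question round: an order in partner near 1 needs partner at the look point, 30% conversion of both substrates together, to stand close to its charge. I assumed that each substrate molecule converted and each protic impurity molecule takes one partner molecule, so 30% conversion takes 0.0600 M of partner on top of what the protic impurity takes.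

3. That leaves the margin m, the partner left at the look point: 0.0300 M in this flask. On that assumption, at fixed conversion, extra partner charged lands wholly in m, so with the rate taken as proportional to m I took the order as the lever L, the charge over m 3.67. The ash run's charge gives 2.14 and the elm run's gives 1.50, so this flask stands far from 1.

4. The simulated runs bear on m. Across the same band of left-handed product, the elm run climbed 2.00 times as fast as the ash run, a reading, while their charges stood at 1.60 to one. Partner left at the middle of that band, elm over ash, is 2.04 if I subtract the protic impurity and the left-handed product; this leaves out any partner taken by the right-handed substrate, which these runs do not show, so it is a rough figure.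

5. If each stray impurity kills one free catalyst, the catalyst order is 1.75, which is a guess. I committed to that and to L.

6. The forecast gave 3 in partner and 1.6 in free catalyst, holding that “the ratio grows because partner is being depleted”. My L stood above the forecast's value in partner.

7. The flask gave 3.7 in partner and 1.8 in free catalyst.

    partner + free catalyst + left-handed substrate → free catalyst + left-handed product (k = 1500 /M²/min)
    free catalyst + stray impurity → spent catalyst (k = 41000 /M/min)
    partner + protic impurity → quenched reagent (k = 8.90 /M/min)
    partner + free catalyst + right-handed substrate → free catalyst + right-handed product (k = 470 /M²/min)

At 10.0 min, partner in the flask went into the step making left-handed product 54 times as fast as into quenched reagent, with protic impurity down to 0.532% of its charge. Partner then stood at 0.0358 M, still above the margin of 0.0300 M, the m behind L of 3.67, that I had reckoned for the look point, which the flask reached at 12.4 min.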